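(The readings are calculated with constants of no real substance; noise was put on by code.)

Percent of the starting material charged is the unit of these readings, but a rate answers to molarity, and the questions below are put to a charge.

in all of them: free enzyme 1.9 µM; impurity 1.2 µM

| flask | starting material | second substrate | remark |
|---|---|---|---|
| elm | 0.025 M | 0.050 M | run made earlier |
| flask | 0.050 M | 0.0500 M |  |

elm run (percent of the starting material charged)

| time / min | target / % | starting material / % |
|---|---|---|
| 8.00 | 25.4 | 74.5 |
| 15.0 | 38.0 | 61.4 |
| 25.0 | 56.2 | 42.6 |
| 30.0 | 63.8 | 36.6 |
| 40.0 | 77.4 | 22.9 |
| 50.0 | 90.9 | 9.6 |
| 60.0 | 100.1 | 0.3 |

(scatter of a reading: 0.5 percentage points)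

- apparent order in free enzyme when 30% of the starting material are converted (percent change of the rate of making target for one percent more free enzyme charged)
- apparent order in second substrate when 30% of the starting material are converted (percent change of the rate of making target for one percent more second substrate charged)
- factor on the rate of making target when 30% of the starting material are converted if second substrate is charged twice over

Start with the elm run. Starting material falls by 0.0131 min⁻¹ of its charge from 25.0 min to 40.0 min, then by 0.0113 min⁻¹ up to 60.0 min. Starting material itself drops from 42.6% to 0.3% there, and the slope changes much less than that. So I treat it as nearly zero order.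

Second substrate is never read. I assume one is used per starting material. Its mean level in the two stretches is then 0.0332 M and 0.0279 M. Call n the local order, the percent change of rate per percent change of the second substrate present. These slopes read n = 0.866, a rough reading given a scatter of 0.5 percentage points.

One objection: the first 8.00 min run faster than these stretches, at 0.0319 min⁻¹, and I cannot say why. But the flask at 30% conversion holds 0.0350 M of second substrate, a level inside the stretches I read.

Still, n is not what is asked. At fixed conversion of a fixed charge of starting material, the amount of second substrate used stays the same when its charge grows, so a percent on the charge is more than a percent on what is present. Call L the charge lever, the charge of second substrate over what stands at that conversion: L = 1.43. Then the order on the charge is L times n, or 1.24. Twice the charge raises the level present by a factor of 2.43, which gives a factor on the rate of 2.16. I trust that less, because 0.0850 M lies above anything the elm run held.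

The forecast says 2.2, 0.8 and 1.7, the second below my 1.24. Its ground: “ordinary saturation kinetics suggest 1 or below”. No run tests the enzyme, so I keep its guess there.

The flask gives 2.4, 1.1 and 1.83.

    starting material + free enzyme ⇌ first complex (K = 410 M⁻¹, k = 53000 M⁻¹ s⁻¹)
    first complex → loaded enzyme + first product (k = 420 s⁻¹)
    second substrate + loaded enzyme ⇌ second complex (K = 7.80 M⁻¹, k = 7800 M⁻¹ s⁻¹)
    second complex → free enzyme + target (k = 46.0 s⁻¹)
    free enzyme + impurity → spent catalyst (k = 2.90 × 10⁵ M⁻¹ s⁻¹)

Divided by L, 1.1 is a local order of 0.771; in the flask with twice the second substrate, a factor of 2.43 in concentration for 1.83 in rate means a lower 0.680. In the flask, second complex falls back 22 times faster than it goes on at 0.808 h, and at 0.500 h the flask holds 30.9% of the catalyst charged as loaded enzyme, the resting state of the round, 7.31% as second complex and 60.7% as spent catalyst.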